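**Strategy.** Ring B (C5–C6–C7–C8–C9–C10, labdane numbering) is opened at C8–C9: the tertiary carbinol C9 flanked by the methyl-bearing C8 is the retron of a reductive ketone–olefin radical cyclisation. Iron-hydride hydrogen-atom transfer to a terminal but-3-enyl group turns C17 into the methyl group and C8 into a radical that closes 6-exo onto the C9 ketone, creating the ring, the C8–C9 bond, both stereocentres and the tertiary alcohol in one operation and giving the target directly. The precursor is a monocyclic ring-A acetate with the finished butenolide side chain on the C9 ketone and the butenyl chain on C5, assembled by an enantioselective aminosiloxydiene Diels–Alder reaction.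

Key step: step 9

Remarks (assumptions):
- Labdane numbering is used in the Why lines: ring A = C1–C5, C10; ring B = C5–C10; side chain C11–C16; C17 = methyl on C8.
- The catalyst antipode in step 2 is taken as the one that gives 5 as drawn; if the sense of induction were opposite, the enantiomeric ligand would be used.
- 3-(2-Bromoethyl)furan (6) is taken as a catalogue compound.

Step 1
Reactants: 1 pent-4-enal; 2 2-(triphenyl-λ5-phosphanylidene)propanal
Product: 3 (2E)-2-methylhepta-2,6-dienal
Conditions: PhMe, 90 °C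
Reagents that add atoms: none
Why: Wittig olefination with a formyl-stabilised ylide is E-selective, which places CHO trans to the butenyl chain, the geometry later transferred to C5/C10.

Step 2
Reactants: 3 (2E)-2-methylhepta-2,6-dienal; 4 (1E)-3-[(tert-butyldimethylsilyl)oxy]-N,N-dimethylbuta-1,3-dien-1-amine
Product: 5 (1R,2S,6S)-6-(but-3-en-1-yl)-4-[(tert-butyldimethylsilyl)oxy]-2-(dimethylamino)-1-methylcyclohex-3-ene-1-carbaldehyde
Conditions: (R,R)-(salen)Cr(III)SbF6 (5 mol %), 4 Å MS, CH2Cl2, −40 → 0 °C
Reagents that add atoms: none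
Why: Catalytic enantioselective Diels–Alder reaction of an aminosiloxydiene with an α-substituted enal: the amino terminus bonds to the α-carbon (C10), suprafacial addition carries the E geometry into the cis relation of the C10 methyl and the C5 butenyl group (CHO trans), and the chiral Lewis acid sets the absolute configuration of both centres (endo amine centre lost in step 3).

Step 3
Reactants: 5 the cycloadduct; 6 3-(2-bromoethyl)furan
Product: 9 (4R,5S)-5-(but-3-en-1-yl)-4-[(1RS)-3-(furan-3-yl)-1-hydroxypropyl]-4-methylcyclohex-2-en-1-one, via Grignard reagent 7 (not isolated), via amino silyl enol ether carbinol 8 (not isolated)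
Conditions: 6, Mg, THF, rt; then 5, THF, −78 → 0 °C; then 0.1 M HCl, THF, 0 °C → rt
Reagents that add atoms: none
Why: Grignard 1,2-addition to the neopentyl aldehyde while the ring ketone is still masked as its silyl enol ether, followed by acid hydrolysis of the enol ether and β-elimination of dimethylamine to unveil the enone; the carbinol centre forms as a mixture and is oxidised in step 5.

Step 4
Reactants: 9 the hydroxy enone
Product: 11 (4S,5R)-5-(but-3-en-1-yl)-4-[(1RS)-3-(furan-3-yl)-1-hydroxypropyl]-4,6,6-trimethylcyclohex-2-en-1-one, via monomethyl enone 10 (not isolated)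
Conditions: LDA (2.2 equiv), THF, −78 °C; MeI (1.1 equiv), −78 → −20 °C; LDA (1.3 equiv), −78 °C; MeI (2 equiv), DMPU, −78 → 0 °C
Reagents that add atoms: iodomethane, CI
Why: Exhaustive α′-alkylation of the kinetic cross-conjugated enolate: the enone has no γ-hydrogen (C10 is quaternary), so only C4 can be deprotonated, and the hindered lithium alkoxide should not be O-methylated at low temperature.

Step 5
Reactants: 11 the gem-dimethyl hydroxy enone
Product: 12 (4S,5S)-5-(but-3-en-1-yl)-4-[3-(furan-3-yl)propanoyl]-4,6,6-trimethylcyclohex-2-en-1-one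
Conditions: Dess–Martin periodinane, NaHCO3, CH2Cl2, 0 °C → rt
Reagents that add atoms: none
Why: Dess–Martin oxidation of the secondary carbinol gives the C9 ketone and merges the two carbinol epimers; furan, enone and terminal alkene are inert.

Step 6
Reactants: 12 the enedione
Product: 13 (3S,4S)-3-(but-3-en-1-yl)-4-[3-(furan-3-yl)propanoyl]-2,2,4-trimethylcyclohexan-1-one
Conditions: [(Ph3P)CuH]6 (0.4 equiv), PhMe, H2O (5 equiv), rt
Reagents that add atoms: none
Why: Stryker conjugate reduction delivers hydride to C1 of the enone only, leaving the isolated terminal alkene, the furan and the non-conjugated C9 ketone untouched.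

Step 7
Reactants: 13 the furan diketone
Product: 15 4-{3-[(1S,2S,4S)-2-(but-3-en-1-yl)-4-hydroxy-1,3,3-trimethylcyclohexyl]-3-oxopropyl}furan-2(5H)-one, via γ-hydroxybutenolide 14 (not isolated)
Conditions: O2, hν, TPP (cat.), i-Pr2NEt, CH2Cl2, −78 °C; then NaBH4, EtOH, −20 → 0 °C; 1 M HCl work-up
Reagents that add atoms: dioxygen, O=O
Why: Singlet-oxygen [4+2] addition to the 3-alkylfuran and base-induced opening of the endoperoxide at the less hindered C15–H give the 4-alkyl-5-hydroxybutenolide (Kernan–Faulkner oxidation), whose open aldehyde form is reduced by NaBH4 and relactonises to the butenolide, while the same hydride reduces the ring ketone C3 from the α-face (opposite the C5 chain and C10 methyl) to the 3S alcohol and should leave the far more hindered C9 ketone.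

Step 8
Reactants: 15 the hydroxy ketone
Product: 16 (1S,3S,4S)-3-(but-3-en-1-yl)-2,2,4-trimethyl-4-[3-(5-oxo-2,5-dihydrofuran-3-yl)propanoyl]cyclohexyl acetate
Conditions: Ac2O, DMAP (cat.), pyridine, CH2Cl2, rt
Reagents that add atoms: acetic anhydride, CC(=O)OC(C)=O
Why: DMAP-catalysed acetylation of the only hydroxyl group, which also locks ring A in the chair with the C5 chain and the C10 acyl group equatorial.

Step 9
Reactants: 16 the keto alkene acetate
Product: 17 (2S,4aS,5R,6R,8aS)-5-hydroxy-1,1,4a,6-tetramethyl-5-[2-(5-oxo-2,5-dihydrofuran-3-yl)ethyl]decahydronaphthalen-2-yl acetate (target)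
Conditions: Fe(acac)3 (0.5 equiv), PhSiH3 (2.5 equiv), degassed EtOH, 60 °C
Reagents that add atoms: none
Why: An iron hydride formed from Fe(acac)3 and PhSiH3 transfers H• to the terminal carbon C17 of the alkene (Markovnikov), the secondary C8 radical adds to the C9 carbonyl carbon, and the alkoxy radical is reduced (Fe(II)/EtOH) to the tertiary alcohol. The closest known reaction type is the iron-mediated HAT radical cyclisation of alkene-tethered ketones (Mukaiyama-type radical generation, reductive ketone–olefin coupling). Ring B closes in the 6-exo-trig mode on C=O through a chair transition state trans-fused to the ring-A chair, the trans fusion being preset by C5 and C10. C8 is set by the new methyl group taking the equatorial site, because the axial one is 1,3-diaxial to the C10 methyl; C9 is set by the carbonyl face, with the CH2CH2 side chain expected equatorial and the oxygen axial (anti to the C10 methyl), which avoids syn-axial contacts of the chain with H5 and H7. The step needs HAT to the isolated alkene and cyclisation before the radical is reduced: the electron-poor β,β-disubstituted butenolide is a poor HAT acceptor and radical trap and is reachable only through 9- or 10-membered rings, and C3 is already an acetate, so no second ketone competes.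

**Compound list**

1 | pent-4-enal | C=CCCC=O | starting material
2 | 2-(triphenyl-λ5-phosphanylidene)propanal | CC(C=O)=P(c1ccccc1)(c1ccccc1)c1ccccc1 | starting material
3 | (2E)-2-methylhepta-2,6-dienal | C=CCC/C=C(\C)C=O | intermediate
4 | (1E)-3-[(tert-butyldimethylsilyl)oxy]-N,N-dimethylbuta-1,3-dien-1-amine | CN(C)/C=C/C(=C)O[Si](C)(C)C(C)(C)C | starting material
5 | (1R,2S,6S)-6-(but-3-en-1-yl)-4-[(tert-butyldimethylsilyl)oxy]-2-(dimethylamino)-1-methylcyclohex-3-ene-1-carbaldehyde | CC(C)(C)[Si](C)(C)OC1=C[C@H](N(C)C)[C@@](C=O)(C)[C@@H](CCC=C)C1 | intermediate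
6 | 3-(2-bromoethyl)furan | BrCCc1ccoc1 | starting material
7 | 2-(furan-3-yl)ethylmagnesium bromide | Br[Mg]CCc1ccoc1 | intermediate
8 | 1-[(1R,2S,6S)-6-(but-3-en-1-yl)-4-[(tert-butyldimethylsilyl)oxy]-2-(dimethylamino)-1-methylcyclohex-3-en-1-yl]-3-(furan-3-yl)propan-1-ol (carbinol epimers, formed as the magnesium alkoxide) | CC(C)(C)[Si](C)(C)OC1=C[C@H](N(C)C)[C@@](C(O)CCc2ccoc2)(C)[C@@H](CCC=C)C1 | intermediate
9 | (4R,5S)-5-(but-3-en-1-yl)-4-[(1RS)-3-(furan-3-yl)-1-hydroxypropyl]-4-methylcyclohex-2-en-1-one | O=C1C=C[C@@](C(O)CCc2ccoc2)(C)[C@@H](CCC=C)C1 | intermediate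
10 | (4S,5S,6RS)-5-(but-3-en-1-yl)-4-[(1RS)-3-(furan-3-yl)-1-hydroxypropyl]-4,6-dimethylcyclohex-2-en-1-one | O=C1C=C[C@@](C(O)CCc2ccoc2)(C)[C@@H](CCC=C)C1C | intermediate
11 | (4S,5R)-5-(but-3-en-1-yl)-4-[(1RS)-3-(furan-3-yl)-1-hydroxypropyl]-4,6,6-trimethylcyclohex-2-en-1-one | O=C1C=C[C@@](C(O)CCc2ccoc2)(C)[C@@H](CCC=C)C1(C)C | intermediate
12 | (4S,5S)-5-(but-3-en-1-yl)-4-[3-(furan-3-yl)propanoyl]-4,6,6-trimethylcyclohex-2-en-1-one | O=C1C=C[C@@](C(=O)CCc2ccoc2)(C)[C@@H](CCC=C)C1(C)C | intermediate
13 | (3S,4S)-3-(but-3-en-1-yl)-4-[3-(furan-3-yl)propanoyl]-2,2,4-trimethylcyclohexan-1-one | O=C1CC[C@@](C(=O)CCc2ccoc2)(C)[C@@H](CCC=C)C1(C)C | intermediate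
14 | (3S,4S)-3-(but-3-en-1-yl)-4-[3-(2-hydroxy-5-oxo-2,5-dihydrofuran-3-yl)propanoyl]-2,2,4-trimethylcyclohexan-1-one (lactol epimers) | O=C1CC[C@@](C(=O)CCC2=CC(=O)OC2O)(C)[C@@H](CCC=C)C1(C)C | intermediate
15 | 4-{3-[(1S,2S,4S)-2-(but-3-en-1-yl)-4-hydroxy-1,3,3-trimethylcyclohexyl]-3-oxopropyl}furan-2(5H)-one | O[C@H]1CC[C@@](C(=O)CCC2=CC(=O)OC2)(C)[C@@H](CCC=C)C1(C)C | intermediate
16 | (1S,3S,4S)-3-(but-3-en-1-yl)-2,2,4-trimethyl-4-[3-(5-oxo-2,5-dihydrofuran-3-yl)propanoyl]cyclohexyl acetate | CC(=O)O[C@H]1CC[C@@](C(=O)CCC2=CC(=O)OC2)(C)[C@@H](CCC=C)C1(C)C | intermediate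
17 | (2S,4aS,5R,6R,8aS)-5-hydroxy-1,1,4a,6-tetramethyl-5-[2-(5-oxo-2,5-dihydrofuran-3-yl)ethyl]decahydronaphthalen-2-yl acetate | CC(=O)O[C@H]1CC[C@@]2(C)[C@@H](CC[C@@H](C)[C@]2(O)CCC2=CC(=O)OC2)C1(C)C | target

**Step count.** Total: 9 steps. Longest linear sequence: 9 steps (1 → 17; 6 enters in step 3).

**Steps most likely to fail**

1. Step 9. HAT to a monosubstituted alkene is slow, so the C8 radical may simply be reduced (net alkene hydrogenation) before it adds to the hindered C9 carbonyl, the addition may revert, or the carbonyl may be attacked on the wrong face.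

2. Step 2. The β-alkyl group lowers the reactivity of the enal, so the cycloaddition may be slow, the diene may decompose first, and facial discrimination by the salen catalyst may erode. The fallback sets out from 3 and uses a cationic oxazaborolidine (CBS-type oxazaborolidine activated with Tf2NH, CH2Cl2, −78 → −20 °C) with 2-(triisopropylsilyloxy)buta-1,3-diene. This should give (1S,6S)-6-(but-3-en-1-yl)-1-methyl-4-[(triisopropylsilyl)oxy]cyclohex-3-ene-1-carbaldehyde F2. Addition of Grignard reagent 7 gives 1-[(1S,6S)-6-(but-3-en-1-yl)-1-methyl-4-[(triisopropylsilyl)oxy]cyclohex-3-en-1-yl]-3-(furan-3-yl)propan-1-ol F3. Saegusa–Ito dehydrogenation of the silyl enol ether (Pd(OAc)2, MeCN, rt) returns to the route at 9.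

3. Step 7. The monocyclic C3 ketone is conformationally mobile, so hydride may attack both faces, and some reduction of the C9 ketone may set in with the excess NaBH4. The fallback sets out from 13 and fixes C3 by reagent control before the furan is oxidised: (R)-Me-CBS/catecholborane (toluene, −78 °C) gives the hydroxy ketone F1. Its photooxygenation (O2, hν, TPP, i-Pr2NEt) gives 4-{3-[(1S,2S,4S)-2-(but-3-en-1-yl)-4-hydroxy-1,3,3-trimethylcyclohexyl]-3-oxopropyl}-5-hydroxyfuran-2(5H)-one F4, and a brief NaBH4 treatment, which now only has to reduce the lactol, returns to the route at 15.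

**Further compounds**

F1 | step 7 | 1-[(1S,2S,4S)-2-(but-3-en-1-yl)-4-hydroxy-1,3,3-trimethylcyclohexyl]-3-(furan-3-yl)propan-1-one | O[C@H]1CC[C@@](C(=O)CCc2ccoc2)(C)[C@@H](CCC=C)C1(C)C
F2 | step 2 | (1S,6S)-6-(but-3-en-1-yl)-1-methyl-4-[(triisopropylsilyl)oxy]cyclohex-3-ene-1-carbaldehyde | CC(C)[Si](C(C)C)(C(C)C)OC1=CC[C@@](C=O)(C)[C@@H](CCC=C)C1
F3 | step 2 | 1-[(1S,6S)-6-(but-3-en-1-yl)-1-methyl-4-[(triisopropylsilyl)oxy]cyclohex-3-en-1-yl]-3-(furan-3-yl)propan-1-ol | CC(C)[Si](C(C)C)(C(C)C)OC1=CC[C@@](C(O)CCc2ccoc2)(C)[C@@H](CCC=C)C1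
F4 | step 7 | 4-{3-[(1S,2S,4S)-2-(but-3-en-1-yl)-4-hydroxy-1,3,3-trimethylcyclohexyl]-3-oxopropyl}-5-hydroxyfuran-2(5H)-one | O[C@H]1CC[C@@](C(=O)CCC2=CC(=O)OC2O)(C)[C@@H](CCC=C)C1(C)C
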